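The north-east run was the one I leaned on for Saturday's flask. These were the flasks, the readings and the questions:

| flask | substrate | partner | free catalyst | impurity | remark | time |
|---|---|---|---|---|---|---|
| north-west | 0.12 M | 0.132 M | 4 mM | 0.95 mM | run made earlier |  |
| south-east | 0.12 M | 0.132 M | 9 mM | 0.95 mM | run made earlier |  |
| north-east | 0.12 M | 0.132 M | 6 mM | 0.47 mM | run made earlier |  |
| Saturday's | 0.12 M | 0.132 M | 6.0 mM | 0.95 mM |  | 6.0 h |
| Sunday's | 0.12 M | 0.132 M | 6.0 mM | 0.95 mM |  | 10 h |

- north-west (time / h: substrate / %, product / %, open intermediate / %): 0.333: 95.6, 0.2, 3.5; 1.00: 90.0, 0.5, 9.3; 1.50: 86.2, 0.3, 13.3; 2.50: 79.2, 1.2, 18.5; 4.00: 72.3, 2.0, 24.8; 5.00: 68.3, 2.1, 27.1; 6.00: 65.8, 3.2, 30.0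
- south-east (time / h: substrate / %, product / %, open intermediate / %): 0.833: 78.1, 0.7, 18.3; 1.50: 67.1, 2.5, 27.7; 2.50: 54.9, 5.1, 36.7; 3.00: 49.7, 6.9, 39.9; 4.00: 41.4, 10.2, 44.0; 5.00: 36.1, 13.4, 47.6; 6.00: 31.4, 15.4, 49.0
- north-east (time / h: substrate / %, product / %, open intermediate / %): 0.500: 89.8, 0, 9.1; 0.833: 84.7, 0.3, 14.1; 1.50: 75.6, 1.4, 21.3; 3.00: 62.1, 3.6, 32.0; 6.00: 45.9, 8.7, 42.9

(readings scatter by 0.3 percentage points)

- the earlier runs were read with a standard deviation of 0.3 percentage points

* which of these there is most of at the end, counted by the substrate in it, Saturday's (substrate / open intermediate / product)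
* which of these there is most of at the end, counted by the substrate in it, Sunday's (substrate / open intermediate / product)
* how much there is at the end of the one of these that leads, in percent of the substrate charged: Saturday's
* how much there is at the end of the one of these that leads, in percent of the substrate charged: Sunday's

I took the impurity to remove free catalyst one for one and called what remains the working catalyst, w = c(free catalyst) − c(impurity). That gave 3.05 mM in the north-west run, 5.53 mM in the north-east run, 8.05 mM in the south-east run and 5.05 mM in both new flasks, so the north-east run stood nearest to the new flasks in w. My doubt was that these runs cannot prove one for one, but for Saturday's flask the assumption enters as a small correction to the north-east reading of 45.9% substrate at 6.00 h.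

The north-west and north-east readings gave a correction of 3.9 points for the lower w. The readings bend, however, and the north-east and south-east pair gave 2.8 points, less, so I used the mean. That put Saturday's substrate at 49.2% and, the same way, its open intermediate at 41.1%.

No run reached 10 h, so for Sunday's flask I held w times time equal: it matched the south-east run at 6.27 h, close to that run's last reading of 49.0% open intermediate and 31.4% substrate. The objection was that the rule flatters a slow flask, since the north-east run at 6.00 h matched the south-east run at 4.12 h, yet its substrate stood 4.5 points higher and its open intermediate 1.1 points lower than the south-east reading at 4.00 h. Sunday's flask trails its match by twice as many hours, so I doubled both gaps and got open intermediate 46.8% against substrate 40.4%.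

The forecast named substrate at 48.7% for Saturday's flask and open intermediate at 44% for Sunday's, a little apart from my figures, and concluded: “The lead therefore switches”.

Saturday's flask gave substrate at 49.3%, and Sunday's gave open intermediate at 46.7%.

    substrate + free catalyst → free catalyst + open intermediate (k = 0.0110 L mol⁻¹ s⁻¹)
    free catalyst + open intermediate ⇌ catalyst intermediate (K = 4.80 L mol⁻¹, k = 0.320 L mol⁻¹ s⁻¹)
    partner + catalyst intermediate → free catalyst + product (k = 0.00820 L mol⁻¹ s⁻¹)
    free catalyst + impurity → spent catalyst A (k = 16.0 L mol⁻¹ s⁻¹)
    substrate + free catalyst → spent catalyst B (k = 5.40 × 10⁻⁴ L mol⁻¹ s⁻¹)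

At 6.00 h in Saturday's flask, open intermediate was being made 2.82 times as fast as it was used up, each step taken net. In Sunday's flask at 10.0 h it stood at 46.7% against substrate at 38.4%. In Saturday's flask, the share that w sets aside, 15.8%, sits beside spent catalyst A at 15.8%, with impurity, the limiting reagent of that step, at 0%. One more flask, like Saturday's but with 10.0 mM of free catalyst, has w of 9.05 mM, above the south-east run, and at 6.00 h it held substrate at 26.9% against that run's reading of 31.4%.

The numbers in the tables stem from a simulated flask with made-up constants; the scatter is artificial.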